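The trap in these runs was to take conversion for yield: in Tuesday's run solid substrate read 0% at 0.333 h, yet target averaged 76.2% over its readings.

| flask | solid substrate | partner | remark | time |
|---|---|---|---|---|
| Saturday's | 0.25 M | 1.5 M | run made earlier |  |
| Tuesday's | 1 M | 1.5 M | run made earlier |  |
| Friday's | 0.50 M | 3 M | run made earlier |  |
| flask | 0.50 M | 1.50 M |  | 2.0 h |

- Saturday's (time / h: solid substrate / %, target / %): 0.200: 0, 99; 0.667: 3, 99; 1.00: 0, 95; 1.50: 0, 100; 2.50: 0, 100
- Tuesday's (time / h: solid substrate / %, target / %): 0.200: 3, 74; 0.333: 0, 75; 0.667: 0, 75; 1.33: 4, 77; 2.50: 0, 80
- Friday's (time / h: solid substrate / %, target / %): 0.500: 0, 97; 1.00: 0, 97; 1.33: 0, 95; 2.00: 3, 100; 2.50: 3, 96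

(readings scatter by 2 percentage points)

- the analysis behind the earlier runs scatters by 2 percentage points, standard deviation
- at the start none of the solid substrate is in solution
- a reading or a percentage of target counts all its forms, free or not
- what has only dissolved of solid substrate counts as not reacted
- the reaction counts as stopped when no species that holds the solid substrate changes by six tenths of a point or more over the second half of the time

- which holds at 2.0 h: what has brought the reaction to rest, or that it has not come to rest (for what has run out or reacted, a solid counts together with what of it has only dissolved) (forward and back rates have come level / it is still moving / all of the solid substrate has reacted)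
- part of the solid substrate that has turned into other species by 2.0 h (what has only dissolved does not count)
- how much target there is at 2.0 h, in percent of the solid substrate charged

My decision was whether to double Saturday's charge of solid substrate while holding [partner] at 1.50 M. Tuesday's shortfall was 23.8% and Saturday's 1.40%, at the same [partner]. I therefore reckoned the shortfall order, the apparent order with which the percentage of charge not found as target grows with the charge of solid substrate at fixed [partner]: 2.04. This is a rough reading, since Saturday's shortfall is smaller than the scatter of 2 percentage points.

Scaling down from Tuesday's run, I expected a shortfall of 5.77% in the flask, so 94.2% target. That is 0.471 M of target against Saturday's 0.246 M, so I charged 0.50 M.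

The forecast said all of the solid substrate has reacted, conversion 100% and target 96% (89% to 100%), with “enough partner for two equivalents and still a moderate excess”. My figure was lower but inside its range.

At 2.0 h the flask gave: all of the solid substrate has reacted, conversion >99.9%, target 96.8%.

    solid substrate + target → side product (k = 0.00526 L mol⁻¹ s⁻¹)
    crystals ⇌ target, rate k2*(cs2 - [target]) while solid is left; crystals form when [target] > cs2 (solubility = 0.380 M, k = 0.253 s⁻¹)
    solid substrate ⇌ dissolved substrate, rate k3*(cs3 - [dissolved substrate]) while solid is left; crystals form when [dissolved substrate] > cs3 (solubility = 0.210 M, k = 0.183 s⁻¹)
    dissolved substrate + partner → target (k = 0.0115 L mol⁻¹ s⁻¹)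
    partner → decomposed reagent (k = 7.23 × 10⁻⁴ s⁻¹)

The flask's shortfall was 3.23%, less than my 5.77%, and the forecast held. With all else held, the flask's target had moved by 5 points at 0.659 M of solid substrate. The neighbour charged with 0.85 M of solid substrate at the same [partner] stood above that charge, and its target fell below the forecast's low end of 89%. The shortfall order gives that neighbour a shortfall of 17.1%, so 82.9% target. It gave 83.7% target, with side product at 16.3%.

The data are simulated from invented constants.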